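**Retrosynthetic overview**
1. Both esters go on last (angelate at C10, 4-hydroxybenzoate at C6). The C10 oxygen comes from electrochemical allylic C–H oxidation of the C8=C9 alkene of O-silyl ferutinin followed by 1,2-reduction, which leads back to diol 16.
2. Ring B (seven-membered) is closed by ring-closing metathesis at C8=C9 between an allyl group on C1 and a 2-methylallyl carbinol on C5 (C6 set by chelate-controlled Grignard addition).
3. Key disconnection: C5–C6 and C1–C10 are made together in a light-driven, silicon-tethered radical cyclization/allyl-transfer cascade from the C4 oxygen. This fixes C5 and the quaternary C1 from C4.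
4. Ring A (five-membered) with the C4 carbinol comes from (S)-terpinen-4-ol by ozonolysis, aldol ring contraction and decarbonylation.
5. Ring order: ring A first, ring B second. The only bought stereocentre is C4.

Assumption: (S)-(+)-terpinen-4-ol is bought in high enantiomeric purity; daucane numbering is used in the text (C1 quaternary ring-fusion carbon, C4 carbinol carbon with isopropyl, C5 ring-fusion CH, C6 and C10 the oxygenated ring-B carbons, C8=C9 the alkene).

**Route**

Step 1
Reactants: 1 (S)-(+)-terpinen-4-ol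
Product: 3 (3S)-3-hydroxy-6-oxo-3-(propan-2-yl)heptanal, via secondary ozonide 2 (not isolated)
Conditions: O3, CH2Cl2/MeOH, −78 °C; then Me2S, −78 → 20 °C
Reagents that add atoms: ozone, [O-][O+]=O
Why: Ozonolysis (Criegee sequence, reductive work-up) cleaves the only alkene to the keto-aldehyde and does not touch the tertiary carbinol stereocentre.

Step 2
Reactants: 3 (3S)-3-hydroxy-6-oxo-3-(propan-2-yl)heptanal
Product: 5 (5R)-5-hydroxy-2-methyl-5-(propan-2-yl)cyclopent-1-ene-1-carbaldehyde, via aldol 4 (not isolated)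
Conditions: piperidine (0.2 equiv), AcOH (0.2 equiv), toluene, 60 °C
Reagents that add atoms: none
Why: Wolinsky-type amine-catalysed intramolecular aldol condensation (aldehyde enamine onto the methyl ketone, five-membered ring, then dehydration) contracts the ring to the tetrasubstituted enal; the carbinol centre cannot epimerise.

Step 3
Reactants: 5 (5R)-5-hydroxy-2-methyl-5-(propan-2-yl)cyclopent-1-ene-1-carbaldehyde
Product: 6 (1R)-3-methyl-1-(propan-2-yl)cyclopent-2-en-1-ol
Conditions: RhCl(PPh3)3 (1.1 equiv), toluene, 110 °C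
Reagents that add atoms: none
Why: Tsuji–Wilkinson decarbonylation replaces the formyl group that built ring A by a vinylic hydrogen with retention, giving the CH alkene terminus (C5) needed for the 5-exo closure of step 5; the stereocentre is untouched.

Step 4
Reactants: 6 (1R)-3-methyl-1-(propan-2-yl)cyclopent-2-en-1-ol; 7 (bromomethyl)chlorodimethylsilane
Product: 8 (bromomethyl)dimethyl{[(1R)-3-methyl-1-(propan-2-yl)cyclopent-2-en-1-yl]oxy}silane
Conditions: imidazole, DMAP (cat.), CH2Cl2, 0 → 20 °C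
Reagents that add atoms: none
Why: Silylation of the tertiary allylic alcohol with the small chlorosilane under nucleophilic catalysis installs the Stork (bromomethyl)dimethylsilyl tether on the C4 oxygen under non-acidic conditions.

Step 5
Reactants: 8 (bromomethyl)dimethyl{[(1R)-3-methyl-1-(propan-2-yl)cyclopent-2-en-1-yl]oxy}silane; 9 allyl phenyl sulfone
Product: 11 (1R,5R,6R)-3,3,6-trimethyl-1-(propan-2-yl)-6-(prop-2-en-1-yl)-2-oxa-3-silabicyclo[3.3.0]octane, via iodide 10 (not isolated)
Conditions: NaI, 4CzIPN (2 mol %), iPr2NEt (3 equiv), 9 (5 equiv), MeCN, blue LEDs (450 nm), 25 °C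
Reagents that add atoms: sodium iodide, [Na+].[I-] (iodine is carried only by 10)
Why: Proposed new method: a tin-free, visible-light Stork silicon-tether cyclization terminated by intermolecular allyl transfer instead of hydrogen transfer. Excited 4CzIPN oxidises iPr2NEt, and the α-aminoalkyl radical abstracts iodine from 10. The silylmethyl radical closes 5-exo onto the CH terminus C5 on the face of the C4 oxygen (cis-fused oxasilolane, forming C5–C6). The tertiary C1 radical then adds to allyl phenyl sulfone on the face anti to the new ring (forming C1–C10, allyl trans to C6, methyl cis). β-Fragmentation releases PhSO2•, which the reduced photocatalyst converts to sulfinate to close the cycle. The closest known reactions are the Stork (bromomethyl)silyl ether cyclization under tin hydride, Stork-type cyclization–trapping, and Keck or sulfone radical allylation.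

Step 6
Reactants: 11 (1R,5R,6R)-3,3,6-trimethyl-1-(propan-2-yl)-6-(prop-2-en-1-yl)-2-oxa-3-silabicyclo[3.3.0]octane
Product: 12 (1R,2S,3R)-2-(hydroxymethyl)-3-methyl-1-(propan-2-yl)-3-(prop-2-en-1-yl)cyclopentan-1-ol
Conditions: KF, KHCO3, 30% H2O2, THF/MeOH, 50 °C
Reagents that add atoms: hydrogen peroxide, OO
Why: Tamao–Fleming oxidation (fluoride-activated peroxide attack at silicon, carbon-to-oxygen shift) turns C6–Si into C6–OH and frees the C4 hydroxyl; the unactivated allyl alkene is inert to basic peroxide.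

Step 7
Reactants: 12 (1R,2S,3R)-2-(hydroxymethyl)-3-methyl-1-(propan-2-yl)-3-(prop-2-en-1-yl)cyclopentan-1-ol
Product: 13 (1R,2R,5R)-2-hydroxy-5-methyl-2-(propan-2-yl)-5-(prop-2-en-1-yl)cyclopentane-1-carbaldehyde
Conditions: TEMPO (10 mol %), PhI(OAc)2 (1.1 equiv), CH2Cl2, 20 °C
Reagents that add atoms: none
Why: Oxoammonium (TEMPO) oxidation takes only the primary alcohol (the tertiary one cannot be oxidised), and C5 is safe because the formyl group already sits on the favoured face, trans to isopropyl and allyl.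

Step 8
Reactants: 13 (1R,2R,5R)-2-hydroxy-5-methyl-2-(propan-2-yl)-5-(prop-2-en-1-yl)cyclopentane-1-carbaldehyde; 14 (2-methylprop-2-en-1-yl)magnesium chloride
Product: 15 (1R,2S,3R)-2-[(1S)-1-hydroxy-3-methylbut-3-en-1-yl]-3-methyl-1-(propan-2-yl)-3-(prop-2-en-1-yl)cyclopentan-1-ol
Conditions: 14 (2.5 equiv), THF, −78 °C; aq. NH4Cl
Reagents that add atoms: none
Why: Grignard addition under Cram-chelate control: the magnesium alkoxide of the C4 hydroxyl (cis to the formyl group) chelates the aldehyde oxygen and the reagent attacks the exposed exo face of the chelate, giving the 1,3-anti diol (6S).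

Step 9
Reactants: 15 (1R,2S,3R)-2-[(1S)-1-hydroxy-3-methylbut-3-en-1-yl]-3-methyl-1-(propan-2-yl)-3-(prop-2-en-1-yl)cyclopentan-1-ol
Product: 16 (3R,3aS,4S,8aR)-6,8a-dimethyl-3-(propan-2-yl)-1,2,3,3a,4,5,8,8a-octahydroazulene-3,4-diol
Conditions: RuCl2(=CHPh)(PCy3)(H2IMes) (second-generation Grubbs catalyst, 5 mol %), CH2Cl2 (0.005 M), 40 °C
Reagents that add atoms: none
Why: Ring-closing metathesis of the allyl and 2-methylallyl groups closes the trans-fused ring B with the trisubstituted C8=C9 alkene in the only possible position; free hydroxyls are tolerated and no stereocentre is touched.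

Step 10
Reactants: 16 the diol; 17 4-[(tert-butyldimethylsilyl)oxy]benzoic acid
Product: 19 (3R,3aS,4S,8aR)-3-hydroxy-6,8a-dimethyl-3-(propan-2-yl)-1,2,3,3a,4,5,8,8a-octahydroazulen-4-yl 4-[(tert-butyldimethylsilyl)oxy]benzoate, via O-acylisourea 18 (not isolated)
Conditions: DCC (1.5 equiv), DMAP (0.3 equiv), CH2Cl2, 20 °C
Reagents that add atoms: N,N'-dicyclohexylcarbodiimide, C(=NC1CCCCC1)=NC1CCCCC1 (its atoms are carried only by 18)
Why: Steglich esterification acylates the secondary C6 hydroxyl while the tertiary C4 hydroxyl stays free; the silyl ether keeps the phenol from self-condensing.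

Step 11
Reactants: 19 O-silyl ferutinin (the benzoate of step 10)
Product: 21 (3R,3aS,4S,8aS)-3-hydroxy-6,8a-dimethyl-8-oxo-3-(propan-2-yl)-1,2,3,3a,4,5,8,8a-octahydroazulen-4-yl 4-[(tert-butyldimethylsilyl)oxy]benzoate, via allylic tert-butyl peroxide 20 (not isolated)
Conditions: tetrachloro-N-hydroxyphthalimide (20 mol %), pyridine, tBuOOH (1.5 equiv), LiClO4, acetone, carbon (RVC) anode and cathode, undivided cell, constant current, 20 °C
Reagents that add atoms: tert-butyl hydroperoxide, CC(C)(C)OO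
Why: Electrochemical allylic C–H oxidation: the anodically formed phthalimide N-oxyl radical abstracts hydrogen from the C10 methylene next to the CH end of the alkene (C7 is deactivated by the neighbouring acyloxy group), and peroxide trapping at the secondary terminus then elimination gives the 8-en-10-one, forming the C10–O bond.

Step 12
Reactants: 21 the 10-oxo benzoate of step 11
Product: 22 (3R,3aS,4S,8S,8aS)-3,8-dihydroxy-6,8a-dimethyl-3-(propan-2-yl)-1,2,3,3a,4,5,8,8a-octahydroazulen-4-yl 4-[(tert-butyldimethylsilyl)oxy]benzoate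
Conditions: NaBH4, CeCl3·7H2O, MeOH, −40 °C
Reagents that add atoms: none
Why: Luche 1,2-reduction: hydride attacks C10 anti to the axial angular methyl on C1, giving the 10β (10S) allylic alcohol; the esters are untouched and the low temperature forestalls vinylogous loss of the C6 acyloxy group.

Step 13
Reactants: 22 the 10β-alcohol of step 12; 23 angelic acid, (2Z)-2-methylbut-2-enoic acid
Product: 25 (3R,3aS,4S,8S,8aS)-4-({4-[(tert-butyldimethylsilyl)oxy]benzoyl}oxy)-3-hydroxy-6,8a-dimethyl-3-(propan-2-yl)-1,2,3,3a,4,5,8,8a-octahydroazulen-8-yl (2Z)-2-methylbut-2-enoate, via mixed anhydride 24 (not isolated)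
Conditions: 2,4,6-trichlorobenzoyl chloride, Et3N, toluene, 20 °C; then 22, 80 °C
Reagents that add atoms: 2,4,6-trichlorobenzoyl chloride, O=C(Cl)c1c(Cl)cc(Cl)cc1Cl (its atoms are carried only by 24)
Why: Yamaguchi-type mixed-anhydride esterification, the standard way to make angelates without Z-to-E isomerisation to the tiglate; only the secondary allylic C10 hydroxyl reacts.

Step 14
Reactants: 25 the silyl-protected diester of step 13
Product: 26 target, (3R,3aS,4S,8S,8aS)-3-hydroxy-4-[(4-hydroxybenzoyl)oxy]-6,8a-dimethyl-3-(propan-2-yl)-1,2,3,3a,4,5,8,8a-octahydroazulen-8-yl (2Z)-2-methylbut-2-enoate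
Conditions: Bu4NF, AcOH (1:1), THF, 0 °C
Reagents that add atoms: none
Why: Fluoride cleavage of the aryl silyl ether (Si–F bond formation), buffered with acetic acid so that both esters and the Z-enoate survive.

**Compound list**
1 | (S)-(+)-terpinen-4-ol, (1S)-4-methyl-1-(propan-2-yl)cyclohex-3-en-1-ol | CC1=CC[C@](O)(C(C)C)CC1 | starting material
2 | secondary ozonide of 1, 1-methyl-4-(propan-2-yl)-7,8,9-trioxabicyclo[4.2.1]nonan-4-ol (carbinol centre as in 1) | CC12CC[C@@](O)(C(C)C)CC(OO1)O2 | intermediate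
3 | (3S)-3-hydroxy-6-oxo-3-(propan-2-yl)heptanal | CC(=O)CC[C@@](O)(C(C)C)CC=O | intermediate
4 | aldol, 2,5-dihydroxy-2-methyl-5-(propan-2-yl)cyclopentane-1-carbaldehyde (C5 carbinol as in 3) | O=CC1C(C)(O)CC[C@@]1(O)C(C)C | intermediate
5 | (5R)-5-hydroxy-2-methyl-5-(propan-2-yl)cyclopent-1-ene-1-carbaldehyde | O=CC1=C(C)CC[C@@]1(O)C(C)C | intermediate
6 | (1R)-3-methyl-1-(propan-2-yl)cyclopent-2-en-1-ol | CC1=C[C@](O)(C(C)C)CC1 | intermediate
7 | (bromomethyl)chlorodimethylsilane | C[Si](C)(Cl)CBr | starting material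
8 | (bromomethyl)dimethyl{[(1R)-3-methyl-1-(propan-2-yl)cyclopent-2-en-1-yl]oxy}silane | CC1=C[C@](O[Si](C)(C)CBr)(C(C)C)CC1 | intermediate
9 | allyl phenyl sulfone, (prop-2-en-1-ylsulfonyl)benzene | C=CCS(=O)(=O)c1ccccc1 | starting material
10 | (iodomethyl)dimethyl{[(1R)-3-methyl-1-(propan-2-yl)cyclopent-2-en-1-yl]oxy}silane | CC1=C[C@](O[Si](C)(C)CI)(C(C)C)CC1 | intermediate
11 | (1R,5R,6R)-3,3,6-trimethyl-1-(propan-2-yl)-6-(prop-2-en-1-yl)-2-oxa-3-silabicyclo[3.3.0]octane (cis-fused; allyl anti to the siloxane ring) | C=CC[C@@]1(C)CC[C@]2(C(C)C)O[Si](C)(C)C[C@H]12 | intermediate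
12 | (1R,2S,3R)-2-(hydroxymethyl)-3-methyl-1-(propan-2-yl)-3-(prop-2-en-1-yl)cyclopentan-1-ol | C=CC[C@@]1(C)CC[C@@](O)(C(C)C)[C@@H]1CO | intermediate
13 | (1R,2R,5R)-2-hydroxy-5-methyl-2-(propan-2-yl)-5-(prop-2-en-1-yl)cyclopentane-1-carbaldehyde | C=CC[C@@]1(C)CC[C@@](O)(C(C)C)[C@@H]1C=O | intermediate
14 | (2-methylprop-2-en-1-yl)magnesium chloride | C=C(C)C[Mg]Cl | starting material
15 | (1R,2S,3R)-2-[(1S)-1-hydroxy-3-methylbut-3-en-1-yl]-3-methyl-1-(propan-2-yl)-3-(prop-2-en-1-yl)cyclopentan-1-ol | C=CC[C@@]1(C)CC[C@@](O)(C(C)C)[C@@H]1[C@@H](O)CC(C)=C | intermediate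
16 | (3R,3aS,4S,8aR)-6,8a-dimethyl-3-(propan-2-yl)-1,2,3,3a,4,5,8,8a-octahydroazulene-3,4-diol | CC1=CC[C@@]2(C)CC[C@@](O)(C(C)C)[C@@H]2[C@@H](O)C1 | intermediate
17 | 4-[(tert-butyldimethylsilyl)oxy]benzoic acid | CC(C)(C)[Si](C)(C)Oc1ccc(cc1)C(=O)O | starting material
18 | O-acylisourea from 17 and DCC | CC(C)(C)[Si](C)(C)Oc1ccc(cc1)C(=O)OC(=NC1CCCCC1)NC1CCCCC1 | intermediate
19 | (3R,3aS,4S,8aR)-3-hydroxy-6,8a-dimethyl-3-(propan-2-yl)-1,2,3,3a,4,5,8,8a-octahydroazulen-4-yl 4-[(tert-butyldimethylsilyl)oxy]benzoate (O-silyl ferutinin) | CC1=CC[C@@]2(C)CC[C@@](O)(C(C)C)[C@@H]2[C@@H](OC(=O)c3ccc(O[Si](C)(C)C(C)(C)C)cc3)C1 | intermediate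
20 | 8-(tert-butylperoxy) derivative of 19 (peroxide on daucane C10, either epimer) | CC1=CC(OOC(C)(C)C)[C@@]2(C)CC[C@@](O)(C(C)C)[C@@H]2[C@@H](OC(=O)c3ccc(O[Si](C)(C)C(C)(C)C)cc3)C1 | intermediate
21 | (3R,3aS,4S,8aS)-3-hydroxy-6,8a-dimethyl-8-oxo-3-(propan-2-yl)-1,2,3,3a,4,5,8,8a-octahydroazulen-4-yl 4-[(tert-butyldimethylsilyl)oxy]benzoate | CC1=CC(=O)[C@@]2(C)CC[C@@](O)(C(C)C)[C@@H]2[C@@H](OC(=O)c3ccc(O[Si](C)(C)C(C)(C)C)cc3)C1 | intermediate
22 | (3R,3aS,4S,8S,8aS)-3,8-dihydroxy-6,8a-dimethyl-3-(propan-2-yl)-1,2,3,3a,4,5,8,8a-octahydroazulen-4-yl 4-[(tert-butyldimethylsilyl)oxy]benzoate | CC1=C[C@H](O)[C@@]2(C)CC[C@@](O)(C(C)C)[C@@H]2[C@@H](OC(=O)c3ccc(O[Si](C)(C)C(C)(C)C)cc3)C1 | intermediate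
23 | angelic acid, (2Z)-2-methylbut-2-enoic acid | C/C=C(/C)C(=O)O | starting material
24 | (2Z)-2-methylbut-2-enoic 2,4,6-trichlorobenzoic anhydride | C/C=C(/C)C(=O)OC(=O)c1c(Cl)cc(Cl)cc1Cl | intermediate
25 | (3R,3aS,4S,8S,8aS)-4-({4-[(tert-butyldimethylsilyl)oxy]benzoyl}oxy)-3-hydroxy-6,8a-dimethyl-3-(propan-2-yl)-1,2,3,3a,4,5,8,8a-octahydroazulen-8-yl (2Z)-2-methylbut-2-enoate | C/C=C(/C)C(=O)O[C@H]1C=C(C)C[C@H](OC(=O)c2ccc(O[Si](C)(C)C(C)(C)C)cc2)[C@@H]2[C@]1(C)CC[C@@]2(O)C(C)C | intermediate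
26 | (3R,3aS,4S,8S,8aS)-3-hydroxy-4-[(4-hydroxybenzoyl)oxy]-6,8a-dimethyl-3-(propan-2-yl)-1,2,3,3a,4,5,8,8a-octahydroazulen-8-yl (2Z)-2-methylbut-2-enoate | C/C=C(/C)C(=O)O[C@H]1C=C(C)C[C@H](OC(=O)c2ccc(O)cc2)[C@@H]2[C@]1(C)CC[C@@]2(O)C(C)C | target

**Step count and risks**
Total step count: 14. Longest linear sequence: 14 steps (from 1; all other inputs are bought).

The three steps most likely to fail:

Step 5 (the proposed new method). Allyl transfer to the hindered tertiary C1 radical may lose to hydrogen abstraction, and the α-aminoalkyl radical may be consumed by the sulfone. Fallback, known chemistry, from 8 back to 11: drop the photocatalytic halogen-atom-transfer/sulfone design for the classical thermal stannane chain, i.e. a Stork cyclization terminated by Keck allylation (8, allyltributylstannane 5 equiv, AIBN, benzene, 80 °C). The stannyl radical abstracts bromine, the same 5-exo closure follows, and the C1 radical is allylated by the stannane with loss of the chain-carrying stannyl radical. No new compound is made on the way.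

Step 8. The chelate-controlled addition may give a poor 6S/6R ratio. Fallback, known chemistry, from 13 back to 16: add 14 without regard to selectivity and oxidise the mixture of 15 and its C6 epimer, the (1R)-carbinol F1, with Dess–Martin periodinane to the single β,γ-unsaturated ketone, 1-[(1R,2R,5R)-2-hydroxy-5-methyl-2-(propan-2-yl)-5-(prop-2-en-1-yl)cyclopentyl]-3-methylbut-3-en-1-one F2. Close ring B with the metathesis catalyst of step 9 to the 6-oxo analogue of 16, F3. Reduce with Me4NBH(OAc)3 in AcOH/MeCN at −25 °C; this hydroxyl-directed reduction delivers hydride from the face of the C4 hydroxyl and gives the 1,3-anti diol 16. All conditions are neutral or acidic, so C5 and the β,γ-alkene are not disturbed.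

Step 11. Hydrogen abstraction may occur at C7 or the C8 methyl instead of C10, or peroxide trapping may occur at the tertiary terminus. Fallback, known chemistry, from 19 back to 21: epoxidise the C8=C9 alkene with mCPBA to the 8,9-epoxide F4. Open it at the less hindered C9 with PhSeNa (from PhSeSePh and NaBH4) to the 8-hydroxy-9-phenylselanyl compound F5. Oxidise with H2O2 to the selenoxide F6, which undergoes syn-elimination towards C10 to the tertiary allylic alcohol with the C9=C10 alkene F7. Oxidative 1,3-transposition with pyridinium chlorochromate, [C5H5NH][CrO3Cl], then gives enone 21 with no regiochemical choice.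

**Further compounds**
F0 | step 5 | none | none
F1 | step 8 | (1R,2S,3R)-2-[(1R)-1-hydroxy-3-methylbut-3-en-1-yl]-3-methyl-1-(propan-2-yl)-3-(prop-2-en-1-yl)cyclopentan-1-ol (C6 epimer of 15) | C=CC[C@@]1(C)CC[C@@](O)(C(C)C)[C@@H]1[C@H](O)CC(C)=C
F2 | step 8 | 1-[(1R,2R,5R)-2-hydroxy-5-methyl-2-(propan-2-yl)-5-(prop-2-en-1-yl)cyclopentyl]-3-methylbut-3-en-1-one | C=CC[C@@]1(C)CC[C@@](O)(C(C)C)[C@@H]1C(=O)CC(C)=C
F3 | step 8 | (3R,3aR,8aR)-3-hydroxy-6,8a-dimethyl-3-(propan-2-yl)-2,3,3a,5,8,8a-hexahydroazulen-4(1H)-one (6-oxo analogue of 16) | CC1=CC[C@@]2(C)CC[C@@](O)(C(C)C)[C@@H]2C(=O)C1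
F4 | step 11 | 8,9-epoxide of 19 (daucane numbering; epoxide face not material) | CC12OC1C[C@@]3(C)CC[C@@](O)(C(C)C)[C@@H]3[C@@H](OC(=O)c4ccc(O[Si](C)(C)C(C)(C)C)cc4)C2
F5 | step 11 | 8-hydroxy-9-(phenylselanyl) derivative of 19 (daucane numbering) | CC1(O)C([Se]c2ccccc2)C[C@@]3(C)CC[C@@](O)(C(C)C)[C@@H]3[C@@H](OC(=O)c4ccc(O[Si](C)(C)C(C)(C)C)cc4)C1
F6 | step 11 | selenoxide of F5 | CC1(O)C([Se](=O)c2ccccc2)C[C@@]3(C)CC[C@@](O)(C(C)C)[C@@H]3[C@@H](OC(=O)c4ccc(O[Si](C)(C)C(C)(C)C)cc4)C1
F7 | step 11 | 8-hydroxy-9-ene isomer of 19 (tertiary allylic alcohol, daucane numbering) | CC1(O)C=C[C@@]2(C)CC[C@@](O)(C(C)C)[C@@H]2[C@@H](OC(=O)c3ccc(O[Si](C)(C)C(C)(C)C)cc3)C1
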